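**Plan**

- Retrosynthesis: ring A is cut at C1–C10 and C3–C4 (together with O–C2), leaving acrolein and a 5-methoxy γ-lactone on the BCD core. The lactone is then cut at O–C10 and C4–C5 (lactate triflate), C7 at C6–C7 (carbonylation), ring D at C13–C16 (vinyl bromide onto ketone), and C8–C15 by reductive alkylation of 6-methoxy-1-indanone.
- Forward: rings B and C come from the indanone, ring D is closed by a Nozaki–Hiyama–Kishi reaction, ring B is carboxylated, oxidized at C10 and alkylated at C5, the γ-lactone is closed as a pseudo ester, and ring A is annulated last.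
- Enabling feature: C4 and C10 are 1,3-related across C5 and tied together by the C19 lactone, so the 5-methoxy lactone is a masked 1,3-zwitterion (enolizable C4, latent acyloxocarbenium C10). C1–C2–C3, with oxygen on C2 and C3, maps onto acrolein (C3 = CHO, C1=C2 = alkene).
- Stereochemistry: C8 by kinetic resolution (C13 follows from C8); C6 and C9 by equilibration; C5 by anti alkylation; C4 and C3 by a convex-face, closed-transition-state aldol; C10 by the tether; C2 by anti addition across C1=C2 with carbonate participation.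

Key step: step 13

Assumption (remark on the chemistry): gibberellane numbering is used for all intermediates, and in ketones 14 and 17 the target configuration at C5, C6 and C9 (cis fusion of rings B and C, trans 1,2-relationships around ring B) is taken to be the thermodynamically preferred one.

**Step 1**
Reactants: 1 6-methoxy-1-indanone; 2 2,3-dibromopropene
Product: 4 rac-7a-(2-bromoprop-2-en-1-yl)-6-methoxy-2,3,5,7a-tetrahydro-1H-inden-1-one, via potassium dienolate 3 (not isolated)
Conditions: K (2.2 equiv), NH3(l)/THF, t-BuOH (1.0 equiv), −78 °C; LiBr; isoprene; then 2, −78 °C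
Reagents that add atoms: none
Why: Birch-type reductive alkylation of an aryl ketone, in which two-electron reduction and para protonation give the cross-conjugated dienolate that is C-alkylated at the ring-fusion carbon C8 by the allylic bromide (the vinylic bromide is inert), so C8 is formed as a racemate.

**Step 2**
Reactants: 4 racemic bromoallyl dienone
Product: 5 (7aS)-7a-(2-bromoprop-2-en-1-yl)-6-methoxy-2,3,5,7a-tetrahydro-1H-inden-1-one (recovered enantiomer)
Conditions: (S)-2-methyl-CBS-oxazaborolidine (0.1 equiv), catecholborane (0.6 equiv), PhMe, −78 °C, to just past half conversion; chromatography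
Reagents that add atoms: none
Why: Corey–Bakshi–Shibata reduction used as a kinetic resolution, because catalyst control (quaternary C8 as the large group) and substrate control (hydride anti to the angular bromoallyl group) coincide only for the (7aR)-ketone, so the (7aS)-ketone should be recovered enriched while catecholborane at low temperature leaves the alkenes alone.

**Step 3**
Reactants: 5 (7aS)-methoxy dienone
Product: 6 (7aR)-7a-(2-bromoprop-2-en-1-yl)-2,3,7,7a-tetrahydro-1H-indene-1,6(5H)-dione
Conditions: oxalic acid (0.2 equiv), THF/H2O (4:1), 0 °C → rt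
Reagents that add atoms: water, O
Why: mild acid hydrolysis of the methyl enol ether releases the C13 ketone while the C9=C11 alkene should stay out of conjugation and C8 is untouched.

**Step 4**
Reactants: 6 bromoallyl diketone
Product: 7 tricyclic 13-hydroxy 6-ketone (C9=C11 alkene, 16-methylene)
Conditions: CrCl2 (6 equiv), NiCl2 (0.05 equiv), DMF, rt
Reagents that add atoms: none
Why: Nozaki–Hiyama–Kishi reaction in which the vinylchromium species adds intramolecularly to the C13 ketone to close five-membered ring D (addition to the C6 ketone would need a four-membered ring), giving the bridgehead tertiary allylic alcohol and the 16-methylene at once with C13 fixed by C8.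

**Step 5**
Reactants: 7 tricyclic 13-hydroxy 6-ketone
Product: 8 13-O-triethylsilyl ether of 7
Conditions: TESOTf, 2,6-lutidine, CH2Cl2, −78 °C
Reagents that add atoms: triethylsilyl trifluoromethanesulfonate, CC[Si](CC)(CC)OS(=O)(=O)C(F)(F)F
Why: silylation of the hindered tertiary alcohol with a silyl triflate protects O13 against the bases and Lewis acids used later.

**Step 6**
Reactants: 8 13-O-TES 6-ketone
Product: 10 C6 enol triflate (C5=C6), via potassium enolate 9 (not isolated)
Conditions: KHMDS, THF, −78 °C; then PhNTf2, −78 → 0 °C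
Reagents that add atoms: N-phenylbis(trifluoromethanesulfonimide), O=S(=O)(N(c1ccccc1)S(=O)(=O)C(F)(F)F)C(F)(F)F
Why: the ketone can enolize only toward C5 because C8 is quaternary, so O-triflation of the enolate should give a single vinyl triflate.

**Step 7**
Reactants: 10 C6 enol triflate
Product: 11 2-(trimethylsilyl)ethyl C6-carboxylate (C5=C6 and C9=C11 diene)
Conditions: Pd(OAc)2 (0.05 equiv), PPh3 (0.1 equiv), CO (1 atm), Me3SiCH2CH2OH (5 equiv), Et3N, DMF, 50 °C
Reagents that add atoms: carbon monoxide, [C-]#[O+]; 2-(trimethylsilyl)ethanol, C[Si](C)(C)CCO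
Why: palladium-catalysed alkoxycarbonylation of a vinyl triflate (oxidative addition, CO insertion, alcoholysis) installs C7 as an ester that fluoride can remove at the end.

**Step 8**
Reactants: 11 diene ester
Product: 12 10-oxo cross-conjugated dienone ester
Conditions: CrO3, 3,5-dimethylpyrazole, CH2Cl2, −20 °C
Reagents that add atoms: chromium trioxide, O=[Cr](=O)=O
Why: allylic oxidation by the CrO3–3,5-dimethylpyrazole complex should occur at the doubly allylic C10 methylene, which has the weakest C–H bonds in the molecule, and gives the cross-conjugated dienone.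

**Step 9**
Reactants: 12 dienone ester
Product: 14 keto ester with 6β-ester and 9β-H, via C6/C9 epimer mixture 13 (not isolated)
Conditions: [(Ph3P)CuH]6 (0.5 equiv of hexamer), PhMe/THF, H2O (2 equiv), rt; then t-BuOK (0.2 equiv), t-BuOH/THF, 0 °C → rt
Reagents that add atoms: none
Why: copper hydride conjugate reduction saturates both conjugated C=C bonds without touching the ketone or the isolated 16-ene, and base equilibration should then bring the epimerizable C6 and C9 to the cis-fused hydrindanone with the C6 ester trans to the C8–C14 bond.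

**Step 10**
Reactants: 14 keto ester; 15 ethyl (S)-2-(trifluoromethylsulfonyloxy)propanoate
Product: 17 keto diester with the propanoate side chain on C5 (α), via lithium enolate 16 (not isolated)
Conditions: LDA (1.05 equiv), THF, −78 °C; then 15, −78 → −30 °C
Reagents that add atoms: none
Why: kinetic enolate alkylation in which LDA deprotonates the less substituted α-carbon C5 and SN2 displacement of the secondary triflate (inversion at C4) takes place anti to the neighbouring C6 ester, setting C5 trans to C6.

**Step 11**
Reactants: 17 keto diester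
Product: 18 keto acid (free C19 carboxylic acid)
Conditions: LiOH (1.5 equiv), THF/H2O (3:1), 0 °C; then 0.5 M HCl to pH 4, 0 °C
Reagents that add atoms: lithium hydroxide, [Li+].[OH-]
Why: saponification should select the unhindered ethyl ester over the C7 ester, which is shielded by the quaternary C8.

**Step 12**
Reactants: 18 keto acid
Product: 19 10-methoxy 19,10-lactone (pseudo ester, cis-fused to ring B)
Conditions: MeOSiMe3 (3 equiv), TMSOTf (0.1 equiv), CH2Cl2, −78 → −30 °C; Et3N quench
Reagents that add atoms: methoxytrimethylsilane, CO[Si](C)(C)C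
Why: acetalization of the C10 ketone with intramolecular capture of the oxocarbenium ion by the C19 carboxyl gives the 5-methoxy γ-lactone, necessarily cis-fused on the face that carries C4, which masks C10 as a latent acyloxocarbenium and leaves C4–H as the most acidic position.

**Step 13**
Reactants: 19 10-methoxy 19,10-lactone; 20 acrolein
Product: 24 fully protected target (2β,3β-cyclic carbonate 13-O-triethylsilyl ether 2-(trimethylsilyl)ethyl ester), via lithium lactone enolate 21 (not isolated), via lithium aldolate 22 (not isolated), via allylic tert-butyl carbonate 23 (not isolated)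
Conditions: LiHMDS (1.1 equiv), PhMe/THF (10:1), −78 °C; 20 (1.5 equiv), −78 °C; Boc2O (1.5 equiv), −78 → −40 °C; then CH2Cl2, 2,6-di-tert-butyl-4-methylpyridine (2 equiv), BF3·OEt2 (4 equiv), −78 → −20 °C
Reagents that add atoms: di-tert-butyl dicarbonate, CC(C)(C)OC(=O)OC(=O)OC(C)(C)C
Why: Proposed new method: the lithium enolate of 19 adds 1,2 to acrolein (C3–C4), the aldolate is trapped as its tert-butyl carbonate, and BF3 then ionizes the C10 methoxy group to an acyloxocarbenium ion that is attacked by the terminal alkene carbon C1 while the carbonate carbonyl oxygen captures the developing C2 cation and the tert-butyl group is lost. The closest known reaction types are lactone-enolate aldol additions, acyliminium or oxocarbenium–alkene (Prins) cyclizations that build bridged bicycles, and cation–olefin cyclizations terminated by tert-butyl carbonates. Ring A closes 6-endo-trig in the Markovnikov sense onto C10 to give the 6-oxabicyclo[3.2.1]octan-7-one, and the carbonate ring closes by 5-exo attack of oxygen on C2. C4 is set by attack on the convex face of the cis-fused bicyclic enolate (anti to C6), C3 by a chair Zimmerman–Traxler transition state in which the methyl group cis to O–Li ends syn to the new oxygen (3β), C10 by the tether because C1 can reach only the face syn to C3, and C2 by antiperiplanar addition across C1=C2 in which the axial 3β-carbonate delivers oxygen to the equatorial 2β position. The step needs 1,2- over 1,4-addition to acrolein (hard lithium enolate at −78 °C), ionization of the tertiary acylal before the allylic carbonate (which sits next to a quaternary carbon bearing a carbonyl) can leave, and the hindered pyridine to keep protons away from the 16-ene.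

**Step 14**
Reactants: 24 fully protected target
Product: 26 target gibberellin (2β,3β,13-triol 19,10-lactone 7-carboxylic acid), via tetrabutylammonium carboxylate 25 (not isolated)
Conditions: TBAF (3 equiv), THF, rt; then K2CO3 (0.2 equiv), MeOH, 0 °C; 0.5 M HCl to pH 3, 0 °C
Reagents that add atoms: none
Why: fluoride desilylation removes the triethylsilyl ether and the 2-(trimethylsilyl)ethyl ester (β-elimination to ethene), and brief carbonate-catalysed methanolysis in the cold opens the cyclic carbonate with retention at C2 and C3, so that the hindered 19,10-lactone and the retro-aldol-prone C3–C4 bond should survive.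

**Compound list**

1 | 6-methoxy-1-indanone | COc1ccc2CCC(=O)c2c1 | starting material
2 | 2,3-dibromopropene | C=C(Br)CBr | starting material
3 | potassium 6-methoxy-3,5-dihydro-2H-inden-1-olate (cross-conjugated dienolate) | [K+].[O-]C1=C2C=C(OC)CC=C2CC1 | intermediate
4 | rac-7a-(2-bromoprop-2-en-1-yl)-6-methoxy-2,3,5,7a-tetrahydro-1H-inden-1-one | C=C(Br)CC12C=C(OC)CC=C1CCC2=O | intermediate
5 | (7aS)-7a-(2-bromoprop-2-en-1-yl)-6-methoxy-2,3,5,7a-tetrahydro-1H-inden-1-one | C=C(Br)C[C@]12C=C(OC)CC=C1CCC2=O | intermediate
6 | (7aR)-7a-(2-bromoprop-2-en-1-yl)-2,3,7,7a-tetrahydro-1H-indene-1,6(5H)-dione (C6 and C13 ketones, C9=C11 alkene) | C=C(Br)C[C@]12CC(=O)CC=C1CCC2=O | intermediate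
7 | tricyclic ketol: ring B cyclopentanone (C6=O) fused to the 13-hydroxy-16-methylene bicyclo[3.2.1]octane, C9=C11 alkene | C=C1C[C@]23C[C@@]1(O)CC=C2CCC3=O | intermediate
8 | 13-O-triethylsilyl ether of 7 | C=C1C[C@]23C[C@@]1(O[Si](CC)(CC)CC)CC=C2CCC3=O | intermediate
9 | potassium C5=C6 enolate of 8 | C=C1C[C@]23C[C@@]1(O[Si](CC)(CC)CC)CC=C2CC=C3[O-].[K+] | intermediate
10 | C6 enol triflate (C5=C6, C9=C11) | C=C1C[C@]23C[C@@]1(O[Si](CC)(CC)CC)CC=C2CC=C3OS(=O)(=O)C(F)(F)F | intermediate
11 | 2-(trimethylsilyl)ethyl C6-carboxylate (C7 ester; C5=C6, C9=C11) | C=C1C[C@]23C[C@@]1(O[Si](CC)(CC)CC)CC=C2CC=C3C(=O)OCC[Si](C)(C)C | intermediate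
12 | 10-oxo dienone ester (C5=C6 and C9=C11 flanking the C10 ketone) | C=C1C[C@]23C[C@@]1(O[Si](CC)(CC)CC)CC=C2C(=O)C=C3C(=O)OCC[Si](C)(C)C | intermediate
13 | 10-oxo keto ester, mixture of C6 and C9 epimers | C=C1C[C@]23C[C@@]1(O[Si](CC)(CC)CC)CCC2C(=O)CC3C(=O)OCC[Si](C)(C)C | intermediate
14 | 10-oxo keto ester, 6β-CO2CH2CH2SiMe3, 9β-H (rings B and C cis-fused) | C=C1C[C@]23C[C@@]1(O[Si](CC)(CC)CC)CC[C@H]2C(=O)C[C@@H]3C(=O)OCC[Si](C)(C)C | intermediate
15 | ethyl (S)-2-(trifluoromethylsulfonyloxy)propanoate | C[C@H](OS(=O)(=O)C(F)(F)F)C(=O)OCC | starting material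
16 | lithium C5=C10 enolate of 14 | C=C1C[C@]23C[C@@]1(O[Si](CC)(CC)CC)CC[C@H]2C([O-])=C[C@@H]3C(=O)OCC[Si](C)(C)C.[Li+] | intermediate
17 | keto diester: 14 carrying a 1-(ethoxycarbonyl)ethyl group on C5 (α, trans to the C6 ester; C4 from inversion of 15) | C=C1C[C@]23C[C@@]1(O[Si](CC)(CC)CC)CC[C@H]2C(=O)[C@@H]([C@H](C)C(=O)OCC)[C@@H]3C(=O)OCC[Si](C)(C)C | intermediate
18 | keto acid: 17 with free C19 carboxylic acid | C=C1C[C@]23C[C@@]1(O[Si](CC)(CC)CC)CC[C@H]2C(=O)[C@@H]([C@H](C)C(=O)O)[C@@H]3C(=O)OCC[Si](C)(C)C | intermediate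
19 | 10β-methoxy 19,10-lactone (γ-lactone cis-fused to ring B on the α face, C4–H) | C=C1C[C@]23C[C@@]1(O[Si](CC)(CC)CC)CC[C@H]2[C@@]5(OC)OC(=O)[C@@H](C)[C@H]5[C@@H]3C(=O)OCC[Si](C)(C)C | intermediate
20 | acrolein | C=CC=O | starting material
21 | lithium C4=C19 enolate of 19 | C=C1C[C@]23C[C@@]1(O[Si](CC)(CC)CC)CC[C@H]2[C@@]5(OC)OC([O-])=C(C)[C@H]5[C@@H]3C(=O)OCC[Si](C)(C)C.[Li+] | intermediate
22 | lithium aldolate: C4 quaternary, C3 alkoxide (3β), vinyl group = C2=C1 | C=C1C[C@]23C[C@@]1(O[Si](CC)(CC)CC)CC[C@H]2[C@@]5(OC)OC(=O)[C@](C)([C@@H]([O-])C=C)[C@H]5[C@@H]3C(=O)OCC[Si](C)(C)C.[Li+] | intermediate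
23 | allylic tert-butyl carbonate of the aldol adduct | C=C1C[C@]23C[C@@]1(O[Si](CC)(CC)CC)CC[C@H]2[C@@]5(OC)OC(=O)[C@](C)([C@@H](OC(=O)OC(C)(C)C)C=C)[C@H]5[C@@H]3C(=O)OCC[Si](C)(C)C | intermediate
24 | fully protected target: 2β,3β-cyclic carbonate, 13-O-triethylsilyl ether, 2-(trimethylsilyl)ethyl ester of 26 | C=C1C[C@]23C[C@@]1(O[Si](CC)(CC)CC)CC[C@H]2[C@@]12C[C@H](OC(=O)O4)[C@H]4[C@@](C)(C(=O)O1)[C@H]2[C@@H]3C(=O)OCC[Si](C)(C)C | intermediate
25 | tetrabutylammonium 7-carboxylate of the 2β,3β-cyclic carbonate of 26 (free 13-OH) | C=C1C[C@]23C[C@@]1(O)CC[C@H]2[C@@]12C[C@H](OC(=O)O4)[C@H]4[C@@](C)(C(=O)O1)[C@H]2[C@@H]3C(=O)[O-].CCCC[N+](CCCC)(CCCC)CCCC | intermediate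
26 | target gibberellin: 2β,3β,13-trihydroxy-20-norgibberell-16-ene-7,19-dioic acid 19,10-lactone | C=C1C[C@]23C[C@@]1(O)CC[C@H]2[C@@]12C[C@H](O)[C@H](O)[C@@](C)(C(=O)O1)[C@H]2[C@@H]3C(=O)O | target

**Step count and risks**

Total step count: 14. Longest linear sequence: 14 steps (from 1).

Steps most likely to fail:

Step 13 (proposed new method). The lactone enolate may fragment with loss of methoxide before it meets acrolein. The aldolate may revert before it is trapped. In the Lewis acid stage the acyloxocarbenium ion may lose a proton, or the carbonate may leave, instead of cyclization taking place. The fallback uses known chemistry, sets out from 17 and returns at 26. Addition of 2-(1,3-dioxolan-2-yl)ethylmagnesium bromide with CeCl3 (THF, −78 °C) to the C10 ketone from the convex β face, followed by lactonization onto the ethyl ester on warming, would give the dioxolane lactone F1. Aqueous acetic acid in THF would unmask the aldehyde F2. An intramolecular aldol of the lactone enolate onto the C3 aldehyde (KHMDS, THF, −78 °C) would close ring A as the 3β-hydroxy lactone F3. Dess–Martin oxidation would give the 3-ketone F4, which can enolize only toward C2. Enolate hydroxylation (KHMDS, then 2-(phenylsulfonyl)-3-phenyloxaziridine) from the β face, away from the lactone bridge, would give the 2β-hydroxy 3-ketone F5. L-Selectride (equatorial attack) would give the 2β,3β-diol F6, and TBAF would then release 26.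

Step 2. The difference in rate between the two enantiomers may be too small, so the recovered ketone would be only partly enriched. The fallback sets out from 4 and returns at 5. NaBH4/CeCl3 reduction (hydride anti to the bromoallyl group) would give the racemic cis alcohol F7. Lipase-catalysed acylation (Candida antarctica lipase B, vinyl acetate) should acetylate the (1R,7aR) enantiomer and leave the (1S,7aS)-alcohol F8, which is separated and oxidized with Dess–Martin periodinane to 5.

Step 10. The enolate may act as a base toward the secondary triflate (elimination to the acrylate) or exchange protons so that C9 is alkylated or epimerized, instead of clean C-alkylation at C5. The fallback sets out from 14 and returns at 17. The kinetic lithium enolate of 14 (LDA, −78 °C) would be added to ethyl pyruvate to give the tertiary aldol F9. Mesylation (MsCl, Et3N, CH2Cl2, 0 °C) would give the tertiary mesylate F10, and elimination with DBU would give the alkylidene keto diester F11. Reduction of this ene-1,4-dicarbonyl unit with zinc in acetic acid, followed by brief equilibration with catalytic t-BuOK, would give 17; the configuration at C4 need not be controlled here because this centre becomes trigonal in enolate 21.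

**Further compounds**

F1 | step 13 | 19,10-lactone carrying a 2-(1,3-dioxolan-2-yl)ethyl group on C10 (β), C4–H | C=C1C[C@]23C[C@@]1(O[Si](CC)(CC)CC)CC[C@H]2[C@@]5(CCC6OCCO6)OC(=O)[C@@H](C)[C@H]5[C@@H]3C(=O)OCC[Si](C)(C)C
F2 | step 13 | 19,10-lactone carrying a 3-oxopropyl group on C10 (C3 aldehyde) | C=C1C[C@]23C[C@@]1(O[Si](CC)(CC)CC)CC[C@H]2[C@@]5(CCC=O)OC(=O)[C@@H](C)[C@H]5[C@@H]3C(=O)OCC[Si](C)(C)C
F3 | step 13 | ring A closed 3β-hydroxy 19,10-lactone, 13-O-triethylsilyl ether 2-(trimethylsilyl)ethyl ester (2-deoxy analogue of F6) | C=C1C[C@]23C[C@@]1(O[Si](CC)(CC)CC)CC[C@H]2[C@@]12CC[C@H](O)[C@@](C)(C(=O)O1)[C@H]2[C@@H]3C(=O)OCC[Si](C)(C)C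
F4 | step 13 | 3-oxo analogue of F3 | C=C1C[C@]23C[C@@]1(O[Si](CC)(CC)CC)CC[C@H]2[C@@]12CCC(=O)[C@@](C)(C(=O)O1)[C@H]2[C@@H]3C(=O)OCC[Si](C)(C)C
F5 | step 13 | 2β-hydroxy-3-oxo analogue of F3 | C=C1C[C@]23C[C@@]1(O[Si](CC)(CC)CC)CC[C@H]2[C@@]12C[C@H](O)C(=O)[C@@](C)(C(=O)O1)[C@H]2[C@@H]3C(=O)OCC[Si](C)(C)C
F6 | step 13 | 13-O-triethylsilyl ether 2-(trimethylsilyl)ethyl ester of target 26 (free 2β,3β-diol) | C=C1C[C@]23C[C@@]1(O[Si](CC)(CC)CC)CC[C@H]2[C@@]12C[C@H](O)[C@H](O)[C@@](C)(C(=O)O1)[C@H]2[C@@H]3C(=O)OCC[Si](C)(C)C
F7 | step 2 | rac-cis-7a-(2-bromoprop-2-en-1-yl)-6-methoxy-2,3,5,7a-tetrahydro-1H-inden-1-ol (OH cis to the bromoallyl group) | C=C(Br)CC12C=C(OC)CC=C1CCC2O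
F8 | step 2 | (1S,7aS)-7a-(2-bromoprop-2-en-1-yl)-6-methoxy-2,3,5,7a-tetrahydro-1H-inden-1-ol | C=C(Br)C[C@]12C=C(OC)CC=C1CC[C@@H]2O
F9 | step 10 | aldol adduct of 14 with ethyl pyruvate (C5 bears C(OH)(CH3)CO2Et, mixture of epimers) | C=C1C[C@]23C[C@@]1(O[Si](CC)(CC)CC)CC[C@H]2C(=O)C(C(C)(O)C(=O)OCC)[C@@H]3C(=O)OCC[Si](C)(C)C
F10 | step 10 | tertiary methanesulfonate of F9 | C=C1C[C@]23C[C@@]1(O[Si](CC)(CC)CC)CC[C@H]2C(=O)C(C(C)(OS(C)(=O)=O)C(=O)OCC)[C@@H]3C(=O)OCC[Si](C)(C)C
F11 | step 10 | alkylidene keto diester (C5=C4, E/Z mixture) | C=C1C[C@]23C[C@@]1(O[Si](CC)(CC)CC)CC[C@H]2C(=O)C(=C(C)C(=O)OCC)[C@@H]3C(=O)OCC[Si](C)(C)C
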